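(The earlier runs and the new flask were generated by integration with made-up constants; scatter was added.)

| flask | starting material | coupling partner | remark | time |
|---|---|---|---|---|
| winter | 35 mM (fed, over 8.0 h) | 0.85 mM | run made earlier; the fed solution adds 0.10 times the starting volume |  |
| spring | 35 mM (fed, over 8.0 h) | 11 mM | run made earlier; the fed solution adds 0.10 times the starting volume |  |
| autumn | 35 mM (fed, over 8.0 h) | 110 mM | run made earlier; the fed solution adds 0.10 times the starting volume |  |
| grey | 35 mM (fed, over 8.0 h) | 1.20 mM | the fed solution adds 0.10 times the starting volume | 30 h |
| amber | 35 mM (fed, over 8.0 h) | 4.00 mM | the fed solution adds 0.10 times the starting volume | 30 h |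
| green | 35 mM (fed, over 8.0 h) | 12.0 mM | the fed solution adds 0.10 times the starting volume | 30 h |
| ochre | 35 mM (fed, over 8.0 h) | 30.0 mM | the fed solution adds 0.10 times the starting volume | 30 h |
| red | 35 mM (fed, over 8.0 h) | 100 mM | the fed solution adds 0.10 times the starting volume | 30 h |

| run | time / h | single product / % |
|---|---|---|
| winter | 2.00 | 3.0 |
| winter | 5.00 | 2.1 |
| winter | 10.0 | 2.3 |
| winter | 15.0 | 0.8 |
| spring | 4.00 | 20.7 |
| spring | 8.00 | 19.0 |
| spring | 12.0 | 16.6 |
| spring | 15.0 | 17.2 |
| autumn | 1.33 | 11.1 |
| autumn | 3.00 | 18.8 |
| autumn | 6.00 | 27.6 |
| autumn | 15.0 | 11.8 |

(scatter of a reading: 1 percentage point)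

- amounts are per litre of the starting volume; all of the dose is in the solution fed
- "hardly changes" means that all values lie within two and a half points (for a concentration: within two and a half percent of the largest)
- percentages count the whole charge, also what has not yet gone in

- amount of single product at the end, in percent of the starting material charged for grey, amber, green, ochre, red, in this order
- the shape of the row from first to last (rises, then falls / hardly changes / falls all the way / falls, then rises / rises all the way)

1. Start with an easy division. If one coupling partner makes one single product, you reckon a ceiling: starting [coupling partner] over charged [starting material]. Below it, you treat coupling partner as the limiting reagent.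

2. Turn the partner charge up from the low end. By hand, the yield follows the ceiling. The winter ceiling is 2.43%, and the early winter readings are 3.0%, 2.1% and 2.3%. The spring ceiling is 31.4%, but the spring reading at 15.0 h is lower, at 17.2%. Spring gives 0.547 for the late reading over the ceiling, the kept share. It carries the scatter of that reading.

3. Turn the partner charge far up and let the time run. By hand, excess partner should attack product. The autumn flask reads 27.6% at 6.00 h, then 11.8% at 15.0 h.

4. Join the two ends. Kept share times ceiling gives me 1.88% for grey, 6.25% for amber and 18.8% for green. For ochre the same product gives 46.9%, which I take as an upper mark. Red lies near autumn and runs longer, so I put it under 11.8%. My row rises, then falls.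

5. The forecast gives 3%, 9%, 18%, 22% and 3%, with the shape rises, then falls. Its ground for the last point is “Red keeps excess partner”. My grey and amber values are lower than its values.

6. The flasks give 1.75%, 5.78%, 16.6%, 35.5% and 7.04%, with the shape rises, then falls.

    starting material + coupling partner → single product (k = 2.83 M⁻¹ min⁻¹)
    coupling partner + single product → bis adduct (k = 0.0663 M⁻¹ min⁻¹)
    coupling partner + bis adduct ⇌ tris adduct (K = 22.0 M⁻¹, k = 0.294 M⁻¹ min⁻¹)
    starting material → decomposition product (k = 3.00 × 10⁻⁶ min⁻¹)
    single product ⇌ isomer of the product (K = 0.953, k = 0.00183 min⁻¹)

The forecast and the flask part at ochre, 22% against 35.5%. The kept share comes to 0.510 in grey and 0.506 in amber, against 0.547 from spring. In grey, the forward half-life of single product into isomer of the product, 6.3 h, is shorter than the 30 h run, while its half-life into bis adduct at 1.43 h, 12 d, is longer than the run. At 30.0 h, grey holds 1.75% single product beside 1.66% isomer of the product and 0.00677% bis adduct.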